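Ring B is opened across C8–C9 and C5–C10. C9, the quaternary centre bearing a methyl group and the arylmethyl arm (C11), is the α-carbon of an α-branched aldehyde whose carbonyl carbon is C10. C8 with its methyl group is the β-carbon of pent-3-en-2-one, which supplies C7, C6 and C5. One amine-catalysed Michael–aldol annulation of racemic 2-methyl-3-(2,3,5,6-tetramethoxyphenyl)propanal therefore forms both bonds, ring B and the C8/C9 stereo pair. The C10=C5–C6=O enone so obtained directs the rest: C1–C4 are attached at C10, hydride sets C10, an aldol closes ring A, and a regio-defined enol triflate becomes the C5=C6 olefin before the aminoquinone is unveiled.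

Key step: step 3

Remark: terpenoid numbering is used for all intermediates (ring A: C1–C5 and C10; ring B: C5–C10; C11 benzylic). It is assumed that reagents attack C10 of the ring B enones anti to the C8 methyl group, so C10 is set by hydride delivery and not by the carbon nucleophile.

Step 1
Reactants: 1 1,2,4,5-tetramethoxybenzene; 2 (E)-3-ethoxy-2-methylprop-2-enal
Product: 5 (E)-2-methyl-3-(2,3,5,6-tetramethoxyphenyl)prop-2-enal, via aryllithium 3 (not isolated), via ethoxyallyl carbinol 4 (not isolated)
Conditions: n-BuLi, THF, 0 °C → rt; 2, −78 → 0 °C; then 2 M HCl, THF, rt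
Reagents that add atoms: none
Why: Directed ortho-lithiation at the ring C–H flanked by two methoxy groups gives 3, which adds to the formyl group of the vinylogous formate 2; aqueous acid then ionises the electron-rich benzylic carbinol with loss of ethanol (hydrolytic allylic transposition of a β-alkoxy enal adduct) to the thermodynamically preferred E enal, and no stereocentre is formed.

Step 2
Reactants: 5 (E)-2-methyl-3-(2,3,5,6-tetramethoxyphenyl)prop-2-enal
Product: 6 rac-2-methyl-3-(2,3,5,6-tetramethoxyphenyl)propanal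
Conditions: H2 (1 atm), Pd/C (5%), EtOAc, rt
Reagents that add atoms: none
Why: Heterogeneous hydrogenation of an α-methylcinnamaldehyde saturates the conjugated C=C much faster than the aldehyde on palladium; the α-stereocentre is formed racemic on purpose, since step 3 passes through the planar enamine.

Step 3
Reactants: 6 rac-2-methyl-3-(2,3,5,6-tetramethoxyphenyl)propanal; 7 (E)-pent-3-en-2-one
Product: 9 (4R,5S)-4,5-dimethyl-4-[(2,3,5,6-tetramethoxyphenyl)methyl]cyclohex-2-en-1-one, via keto aldehyde 8 (not isolated)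
Conditions: (R)-N-(4-dodecylphenylsulfonyl)pyrrolidine-2-carboxamide (20 mol %), 7 (3 equiv), 4 Å MS, ClCH2CH2Cl, rt; then p-TsOH·H2O (30 mol %), 60 °C
Reagents that add atoms: none
Why: The pyrrolidine nitrogen of the catalyst condenses with racemic 6 to a planar enamine, which wipes out the old stereocentre and should be E because the bulky di-ortho-methoxybenzyl arm avoids the ring of the amine; C9 of this enamine then adds to C8 of 7 (enamine Michael addition), and the C10 iminium or aldehyde so formed is attacked by the enol carbon C5 of the methyl ketone, after which loss of the amine or of water gives the enone (intramolecular Mannich or aldol condensation). The closest known reaction type is the amine-catalysed enantioselective Robinson-type annulation of α-branched aldehydes with enones to 4,4-disubstituted cyclohexenones. Ring B closes in the 6-(enolendo)-exo-trig mode. C9 (R) is set by the catalyst, whose sulfonamide N–H binds the carbonyl group of 7 and delivers it to one enamine face (the R antipode is chosen from the hydrogen-bond-directed enamine model); C8 (S) is set by the relative topicity of a synclinal transition state in which C7–C6=O lies over the enamine nitrogen and the C8 methyl group points away from the enamine C=C, which puts the two methyl groups cis on the ring. The step needs enantioface selectivity at C9, simple diastereoselectivity between C8 and C9 and cross- over self-condensation; the uniform E geometry of enamine and enone secures the first two, and the α-branching of 6 (no aldehyde self-aldol, no epimerisable centre in 8 or 9) together with an excess of 7 secures the third.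

Step 4
Reactants: 9 (4R,5S)-4,5-dimethyl-4-[(2,3,5,6-tetramethoxyphenyl)methyl]cyclohex-2-en-1-one; 10 2-(3-chloropropyl)-2-methyl-1,3-dioxolane
Product: 12 trimethyl({(3S,4R,5S)-4,5-dimethyl-3-[3-(2-methyl-1,3-dioxolan-2-yl)propyl]-4-[(2,3,5,6-tetramethoxyphenyl)methyl]cyclohex-1-en-1-yl}oxy)silane, via Grignard reagent 11 (not isolated)
Conditions: 10, Mg, THF, 50 °C; then 9, CuBr·SMe2 (10 mol %), Me3SiCl, THF, −78 → −30 °C; Et3N, aq. NaHCO3 work-up
Reagents that add atoms: chlorotrimethylsilane C[Si](C)(C)Cl
Why: Copper-catalysed conjugate addition of a Grignard reagent, accelerated by chlorotrimethylsilane, tolerates the neopentylic β-carbon C10 and traps the enolate regiospecifically as the C5=C6 silyl enol ether; the chain is expected to enter trans to the C8 methyl group (axial attack that avoids a syn-axial methyl), which is the wrong C10 configuration but is erased in step 5, so either epimer serves.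

Step 5
Reactants: 12 trimethylsilyl enol ether from step 4
Product: 13 (4R,5S)-4,5-dimethyl-3-[3-(2-methyl-1,3-dioxolan-2-yl)propyl]-4-[(2,3,5,6-tetramethoxyphenyl)methyl]cyclohex-2-en-1-one
Conditions: Pd(OAc)2 (10 mol %), O2 (1 atm), DMSO, 40 °C
Reagents that add atoms: none
Why: Saegusa–Ito oxidation: divalent palladium adds at C5 of the silyl enol ether and syn β-hydride elimination of H10, the only β-hydrogen of the α-palladio ketone, gives the 3-substituted enone while oxygen returns zerovalent palladium to the divalent state; C10 becomes trigonal so that it can be set afresh by hydride.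

Step 6
Reactants: 13 (4R,5S)-4,5-dimethyl-3-[3-(2-methyl-1,3-dioxolan-2-yl)propyl]-4-[(2,3,5,6-tetramethoxyphenyl)methyl]cyclohex-2-en-1-one
Product: 16 (3S,4R,4aS)-3,4,8-trimethyl-4-[(2,3,5,6-tetramethoxyphenyl)methyl]-3,4,4a,5,6,7-hexahydronaphthalen-1(2H)-one, via silyl enol ether 14 (not isolated), via diketone 15 (not isolated)
Conditions: (IPr)CuCl (5 mol %; IPr = 1,3-bis(2,6-diisopropylphenyl)imidazol-2-ylidene), NaOt-Bu (5 mol %), PhMe2SiH (2 equiv), toluene, 0 °C → rt; then 3 M aq. HCl, THF, 60 °C
Reagents that add atoms: none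
Why: Ligated copper hydride 1,4-reduction (hydrocupration, then silyl transfer) should deliver hydride to C10 axially on the face anti to the C8 methyl group, through the half-chair with the C9 methyl group axial, so that H10 ends cis to C11 and the chain cis to both methyl groups (C10 R); aqueous acid then cleaves the silyl enol ether and the dioxolane, and the 1,7-diketone closes ring A by intramolecular aldol condensation of C5 onto C4 (6-(enolendo)-exo-trig), the only aldol that can dehydrate to a conjugated enone.

Step 7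
Reactants: 16 bicyclic enone from step 6
Product: 18 (3S,4R,4aS)-3,4,8,8-tetramethyl-4-[(2,3,5,6-tetramethoxyphenyl)methyl]-2,3,4,4a,5,6,7,8-octahydronaphthalen-1-yl trifluoromethanesulfonate, via lithium enolate 17 (not isolated)
Conditions: Me2CuLi (from MeLi, CuI), Et2O, −20 → 0 °C; then PhNTf2, THF/DMPU, 0 °C → rt
Reagents that add atoms: lithium dimethylcuprate [Li+].C[Cu-]C; N-phenylbis(trifluoromethanesulfonimide) O=S(=O)(N(c1ccccc1)S(=O)(=O)C(F)(F)F)C(F)(F)F
Why: Conjugate addition of lithium dimethylcuprate to the s-cis alkylidene ketone (the pulegone type) makes the gem-dimethyl carbon C4 without a new stereocentre and releases the C5=C6 enolate, which is sulfonylated on oxygen by PhNTf2 (regiospecific enolate trapping); enolisation of the saturated ketone, which would go towards C7, could not give this regiochemistry.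

Step 8
Reactants: 18 enol triflate from step 7
Product: 19 3-{[(1R,2S,8aS)-1,2,5,5-tetramethyl-1,2,3,5,6,7,8,8a-octahydronaphthalen-1-yl]methyl}-1,2,4,5-tetramethoxybenzene
Conditions: Pd(OAc)2 (5 mol %), PPh3 (10 mol %), HCO2H, n-Bu3N, DMF, 60 °C
Reagents that add atoms: none
Why: Palladium-catalysed formate reduction of an enol triflate: oxidative addition of zerovalent palladium at C6–O, formate exchange, loss of CO2 and reductive elimination of C6–H leave the olefin exactly at C5=C6, and no stereocentre is touched.

Step 9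
Reactants: 19 tetramethoxyarene from step 8
Product: 20 2,5-dimethoxy-3-{[(1R,2S,8aS)-1,2,5,5-tetramethyl-1,2,3,5,6,7,8,8a-octahydronaphthalen-1-yl]methyl}cyclohexa-2,5-diene-1,4-dione
Conditions: (NH4)2Ce(NO3)6 (2.5 equiv), MeCN–H2O, 0 °C
Reagents that add atoms: water O
Why: Oxidative demethylation of a 1,4-dimethoxyarene with tetravalent cerium (electron transfer from the arene, attack of water, loss of methanol) gives the 2,5-dimethoxy-1,4-benzoquinone, the two para pairs being equivalent by the symmetry of the ring; the isolated trisubstituted olefin is far harder to oxidise than the tetramethoxyarene.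

Step 10
Reactants: 20 dimethoxyquinone from step 9
Product: 21 2-hydroxy-5-methoxy-3-{[(1R,2S,8aS)-1,2,5,5-tetramethyl-1,2,3,5,6,7,8,8a-octahydronaphthalen-1-yl]methyl}cyclohexa-2,5-diene-1,4-dione
Conditions: KOH, MeOH–H2O, rt; then 1 M HCl
Reagents that add atoms: potassium hydroxide [K+].[OH-]
Why: Saponification of a vinylogous ester by addition–elimination; in 3-alkyl-2,5-dimethoxybenzoquinones hydroxide is known to replace the methoxy group next to the alkyl arm (it is twisted out of conjugation and should be the more electrophilic site), and the vinylogous carboxylate formed stops a second hydrolysis.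

Step 11
Reactants: 21 hydroxy methoxy quinone from step 10; 22 3-methylbutan-1-amine
Product: 23 nakijiquinone M, 2-hydroxy-5-[(3-methylbutyl)amino]-3-{[(1R,2S,8aS)-1,2,5,5-tetramethyl-1,2,3,5,6,7,8,8a-octahydronaphthalen-1-yl]methyl}cyclohexa-2,5-diene-1,4-dione
Conditions: 22 (5 equiv), EtOH, rt
Reagents that add atoms: none
Why: Addition–elimination of the primary amine at the remaining vinylogous ester carbon (the C–OMe next to the ring C–H) gives the vinylogous amide; the hydroxy group, present as its ammonium salt, is not displaced and no stereocentre is involved.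

Compound list
1 | 1,2,4,5-tetramethoxybenzene | COc1cc(OC)c(OC)cc1OC | starting material
2 | (E)-3-ethoxy-2-methylprop-2-enal | CCO/C=C(\C)C=O | starting material
3 | (2,3,5,6-tetramethoxyphenyl)lithium | COc1cc(OC)c(OC)c([Li])c1OC | intermediate
4 | (E)-3-ethoxy-2-methyl-1-(2,3,5,6-tetramethoxyphenyl)prop-2-en-1-ol (racemic; lithium alkoxide until the acid is added) | CCO/C=C(\C)C(O)c1c(OC)c(OC)cc(OC)c1OC | intermediate
5 | (E)-2-methyl-3-(2,3,5,6-tetramethoxyphenyl)prop-2-enal | COc1cc(OC)c(OC)c(/C=C(\C)C=O)c1OC | intermediate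
6 | rac-2-methyl-3-(2,3,5,6-tetramethoxyphenyl)propanal | COc1cc(OC)c(OC)c(CC(C)C=O)c1OC | intermediate
7 | (E)-pent-3-en-2-one | C/C=C/C(C)=O | starting material
8 | (2R,3S)-2,3-dimethyl-5-oxo-2-[(2,3,5,6-tetramethoxyphenyl)methyl]hexanal | COc1cc(OC)c(OC)c(C[C@@](C)(C=O)[C@@H](C)CC(C)=O)c1OC | intermediate
9 | (4R,5S)-4,5-dimethyl-4-[(2,3,5,6-tetramethoxyphenyl)methyl]cyclohex-2-en-1-one | COc1cc(OC)c(OC)c(C[C@@]2(C)C=CC(=O)C[C@@H]2C)c1OC | intermediate
10 | 2-(3-chloropropyl)-2-methyl-1,3-dioxolane | CC1(CCCCl)OCCO1 | starting material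
11 | [3-(2-methyl-1,3-dioxolan-2-yl)propyl]magnesium chloride | CC1(CCC[Mg]Cl)OCCO1 | intermediate
12 | trimethyl({(3S,4R,5S)-4,5-dimethyl-3-[3-(2-methyl-1,3-dioxolan-2-yl)propyl]-4-[(2,3,5,6-tetramethoxyphenyl)methyl]cyclohex-1-en-1-yl}oxy)silane (chain trans to the C8 methyl group) | COc1cc(OC)c(OC)c(C[C@@]2(C)[C@@H](CCCC3(C)OCCO3)C=C(O[Si](C)(C)C)C[C@@H]2C)c1OC | intermediate
13 | (4R,5S)-4,5-dimethyl-3-[3-(2-methyl-1,3-dioxolan-2-yl)propyl]-4-[(2,3,5,6-tetramethoxyphenyl)methyl]cyclohex-2-en-1-one | COc1cc(OC)c(OC)c(C[C@@]2(C)C(CCCC3(C)OCCO3)=CC(=O)C[C@@H]2C)c1OC | intermediate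
14 | dimethyl(phenyl)({(3R,4R,5S)-4,5-dimethyl-3-[3-(2-methyl-1,3-dioxolan-2-yl)propyl]-4-[(2,3,5,6-tetramethoxyphenyl)methyl]cyclohex-1-en-1-yl}oxy)silane (chain cis to both methyl groups) | COc1cc(OC)c(OC)c(C[C@@]2(C)[C@H](CCCC3(C)OCCO3)C=C(O[Si](C)(C)c3ccccc3)C[C@@H]2C)c1OC | intermediate
15 | (3R,4R,5S)-4,5-dimethyl-3-(4-oxopentyl)-4-[(2,3,5,6-tetramethoxyphenyl)methyl]cyclohexan-1-one | COc1cc(OC)c(OC)c(C[C@@]2(C)[C@H](CCCC(C)=O)CC(=O)C[C@@H]2C)c1OC | intermediate
16 | (3S,4R,4aS)-3,4,8-trimethyl-4-[(2,3,5,6-tetramethoxyphenyl)methyl]-3,4,4a,5,6,7-hexahydronaphthalen-1(2H)-one (6-oxo, C4=C5; 8S,9R,10S) | COc1cc(OC)c(OC)c(C[C@@]2(C)[C@@H]3CCCC(C)=C3C(=O)C[C@@H]2C)c1OC | intermediate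
17 | lithium (3S,4R,4aS)-3,4,8,8-tetramethyl-4-[(2,3,5,6-tetramethoxyphenyl)methyl]-2,3,4,4a,5,6,7,8-octahydronaphthalen-1-olate | COc1cc(OC)c(OC)c(C[C@@]2(C)[C@@H]3CCCC(C)(C)C3=C(O[Li])C[C@@H]2C)c1OC | intermediate
18 | (3S,4R,4aS)-3,4,8,8-tetramethyl-4-[(2,3,5,6-tetramethoxyphenyl)methyl]-2,3,4,4a,5,6,7,8-octahydronaphthalen-1-yl trifluoromethanesulfonate | COc1cc(OC)c(OC)c(C[C@@]2(C)[C@@H]3CCCC(C)(C)C3=C(OS(=O)(=O)C(F)(F)F)C[C@@H]2C)c1OC | intermediate
19 | 3-{[(1R,2S,8aS)-1,2,5,5-tetramethyl-1,2,3,5,6,7,8,8a-octahydronaphthalen-1-yl]methyl}-1,2,4,5-tetramethoxybenzene | COc1cc(OC)c(OC)c(C[C@@]2(C)[C@@H]3CCCC(C)(C)C3=CC[C@@H]2C)c1OC | intermediate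
20 | 2,5-dimethoxy-3-{[(1R,2S,8aS)-1,2,5,5-tetramethyl-1,2,3,5,6,7,8,8a-octahydronaphthalen-1-yl]methyl}cyclohexa-2,5-diene-1,4-dione | COC1=CC(=O)C(OC)=C(C[C@@]2(C)[C@@H]3CCCC(C)(C)C3=CC[C@@H]2C)C1=O | intermediate
21 | 2-hydroxy-5-methoxy-3-{[(1R,2S,8aS)-1,2,5,5-tetramethyl-1,2,3,5,6,7,8,8a-octahydronaphthalen-1-yl]methyl}cyclohexa-2,5-diene-1,4-dione | COC1=CC(=O)C(O)=C(C[C@@]2(C)[C@@H]3CCCC(C)(C)C3=CC[C@@H]2C)C1=O | intermediate
22 | 3-methylbutan-1-amine | CC(C)CCN | starting material
23 | nakijiquinone M, 2-hydroxy-5-[(3-methylbutyl)amino]-3-{[(1R,2S,8aS)-1,2,5,5-tetramethyl-1,2,3,5,6,7,8,8a-octahydronaphthalen-1-yl]methyl}cyclohexa-2,5-diene-1,4-dione | CC(C)CCNC1=CC(=O)C(O)=C(C[C@@]2(C)[C@@H]3CCCC(C)(C)C3=CC[C@@H]2C)C1=O | target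

Total step count: 11. Longest linear sequence: 11 steps (1 to 23).

Steps most likely to fail

Step 3. The hindered enamine may add only slowly to a β-substituted enone. Enantio- and diastereoselectivity may also erode if the enamine forms as a mixture of geometries or if the sense of face shielding is opposite to the model; in the latter case the S catalyst is used. The fallback sets out from 6 and comes back at 9, replacing the catalytic enamine by a stoichiometric chiral imine. Compound 6 is condensed with (S)-1-phenylethylamine (toluene, reflux, removal of water) to the imine (E)-N-[(1S)-1-phenylethyl]-2-methyl-3-(2,3,5,6-tetramethoxyphenyl)propan-1-imine F1. Its secondary enamine tautomer should add to 7 on heating (neat or THF, 60 °C) through a compact transition state with internal transfer of the N–H hydrogen to C7, to give the adduct imine F2. Aqueous acetic acid frees 8 and the amine, and p-TsOH in toluene at 80 °C closes ring B to 9.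

Step 6. Hydride delivery to C10 may show poor or reversed facial selectivity, the hindered enone may react slowly, or 1,2-reduction may compete. The fallback sets out from 9 and comes back at 16; it sets C10 by C–C bond formation and not by C–H bond formation, which uses the same facial bias of ring B in the opposite sense. Copper-catalysed addition of 11 to 9 (CuBr·SMe2, THF, −78 °C) with a protic quench would give (3R,4R,5S)-4,5-dimethyl-3-[3-(2-methyl-1,3-dioxolan-2-yl)propyl]-4-[(2,3,5,6-tetramethoxyphenyl)methyl]cyclohexan-1-one F3 if the chain enters anti to C11. Aqueous 3 M HCl in THF at 60 °C then gives 16 by way of 15. Steps 4 to 6 are thereby shortened to two operations.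

Step 7. Conjugate addition to the tetrasubstituted enone may be incomplete, 1,2-addition may compete, or the hindered enolate may be sulfonylated incompletely. The fallback sets out from 16 and comes back at 18; it brings in the second C4 methyl group as a cyclopropane methylene. Luche reduction (NaBH4, CeCl3·7H2O, MeOH) gives the allylic alcohol F4. Hydroxyl-directed Simmons–Smith cyclopropanation (Et2Zn, CH2I2, CH2Cl2) gives the cyclopropyl carbinol F5, in which CH2 bridges C4 and C5. Swern oxidation gives the cyclopropyl ketone F6. Lithium in liquid ammonia should cleave the exocyclic C5–CH2 bond (primary carbanion, protonated by ammonia to the methyl group) and give the same lithium enolate 17, which PhNTf2 converts to 18. The new centres of F4 to F6 at C4, C5 and C6 are lost again and are left open.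

Further compounds
F1 | step 3 | (E)-N-[(1S)-1-phenylethyl]-2-methyl-3-(2,3,5,6-tetramethoxyphenyl)propan-1-imine (both C2 epimers) | COc1cc(OC)c(OC)c(CC(C)/C=N/[C@@H](C)c2ccccc2)c1OC
F2 | step 3 | (3S,4R)-3,4-dimethyl-5-{[(1S)-1-phenylethyl]imino}-4-[(2,3,5,6-tetramethoxyphenyl)methyl]pentan-2-one (adduct imine of 8) | COc1cc(OC)c(OC)c(C[C@@](C)(/C=N/[C@@H](C)c2ccccc2)[C@@H](C)CC(C)=O)c1OC
F3 | step 6 | (3R,4R,5S)-4,5-dimethyl-3-[3-(2-methyl-1,3-dioxolan-2-yl)propyl]-4-[(2,3,5,6-tetramethoxyphenyl)methyl]cyclohexan-1-one | COc1cc(OC)c(OC)c(C[C@@]2(C)[C@H](CCCC3(C)OCCO3)CC(=O)C[C@@H]2C)c1OC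
F4 | step 7 | (3S,4R,4aS)-3,4,8-trimethyl-4-[(2,3,5,6-tetramethoxyphenyl)methyl]-1,2,3,4,4a,5,6,7-octahydronaphthalen-1-ol (either C1 epimer) | COc1cc(OC)c(OC)c(C[C@@]2(C)[C@@H]3CCCC(C)=C3C(O)C[C@@H]2C)c1OC
F5 | step 7 | cyclopropyl carbinol: 6-hydroxy compound with a CH2 bridge between C4 and C5 (8S,9R,10S) | COc1cc(OC)c(OC)c(C[C@@]2(C)[C@@H]3CCCC4(C)CC34C(O)C[C@@H]2C)c1OC
F6 | step 7 | cyclopropyl ketone: 6-oxo compound with a CH2 bridge between C4 and C5 (8S,9R,10S) | COc1cc(OC)c(OC)c(C[C@@]2(C)[C@@H]3CCCC4(C)CC34C(=O)C[C@@H]2C)c1OC
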